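The readings are simulated on assumed constants, noise included.

One mol% of catalyst is the unit of this decision. The flask repeats the south-east run, 1.5 M of substrate fed over 10 min, but with 4 mol% of catalyst in place of 2 mol%. Is that extra catalyst worth charging?

| setting | east | south-west | south-east | flask |
|---|---|---|---|---|
| substrate | 0.75 M (fed, over 10 min) | 1.1 M (fed, over 10 min) | 1.5 M (fed, over 10 min) | 1.5 M (fed, over 10 min) |
| catalyst | 4 mol% | 4 mol% | 2 mol% | 4 mol% |
| remark | run made earlier; the fed solution adds 0.25 times the starting volume | run made earlier; the fed solution adds 0.25 times the starting volume | run made earlier; the fed solution adds 0.25 times the starting volume | the fed solution adds 0.25 times the starting volume |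
| time |  |  |  | 20 min |

| run | time / min | isomer of the product A / % | target / % | isomer of the product B / % | substrate / % |
|---|---|---|---|---|---|
| east | 5.00 | 0 | 4.1 | 5.7 | 37.9 |
| east | 10.0 | 0.6 | 14.0 | 11.2 | 71.6 |
| east | 15.0 | 1.8 | 23.2 | 10.3 | 62.6 |
| east | 20.0 | 1.2 | 27.5 | 10.5 | 57.3 |
| south-west | 1.50 | 0 | 0.7 | 0.7 | 12.3 |
| south-west | 4.00 | 0.3 | 3.2 | 4.5 | 30.3 |
| south-west | 8.00 | 0 | 9.9 | 8.8 | 57.9 |
| south-west | 20.0 | 2.4 | 28.2 | 10.5 | 57.1 |
| south-east | 1.50 | 0.4 | 0.7 | 1.8 | 12.1 |
| south-east | 4.00 | 0 | 2.5 | 4.7 | 31.6 |
| south-east | 8.00 | 0.8 | 9.8 | 9.0 | 58.7 |
| south-east | 20.0 | 0.5 | 28.6 | 9.6 | 59.2 |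

(scatter of a reading: 0.5 percentage points)

- amounts are per litre of the starting volume; all of the dose is in the solution fed
- percentages count the whole charge, also what has not yet gone in
- a reading or a percentage of substrate is of its free form alone

1. the species in which most of what was charged as substrate, at 20 min sits (target / substrate / isomer of the product A / isomer of the product B)
2. the largest share itself, whichever of these holds it, in percent of the substrate charged

The large part of the answer can be read directly from the runs, so only a correction needs reckoning. Averaged over the east and south-west runs, both at 4 mol%, the whole charge less the sum of the readings at 20.0 min comes to 2.65%; this is the unread share. The south-east run gives 2.10%. The difference of 0.55 percentage points is smaller than the 1 point scatter of one such sum, so this reckoning carries the one unread share to the flask. Any gain has to be judged on target, not on this share. Averaged over the east and south-west runs at 4 mol%, free substrate reads 57.2% against 59.2% in the south-east run, but target reads 27.8% against 28.6%. Those two runs also hold less substrate than the south-east run, so the comparison is not of catalyst by itself, yet the target readings show no gain at the higher loading.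

Averaged over the east, south-west and south-east runs, the products stand at target 28.1%, isomer of the product B 10.2% and isomer of the product A 1.37%. Subtracting these and the unread share leaves the flask 57.7% of free substrate, more than any product. The decision is to keep 2 mol% unless the flask shows otherwise.

The forecast names substrate at 57%, which is 0.70 points below this reckoning. Its grounds are these: “At 4 mol%, free substrate should sit slightly lower.”

The flask gives substrate at 57.2%, with target at 27.9%.

    substrate ⇌ target (K = 0.660, k = 8.10 × 10⁻⁴ /s)
    substrate + catalyst ⇌ isomer of the product A + catalyst, rate k2*[substrate]*[catalyst] forward; the back reaction follows from the equilibrium constant (K = 0.0830, k = 0.00390 /M/s)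
    substrate ⇌ isomer of the product B (K = 0.170, k = 0.00390 /s)
    substrate + catalyst ⇌ idle complex, settled at all times (K = 6.00 /M)

With the flask's products as found, the unread share leaves 57.8% of free substrate, against 57.2% found. In the flask, 80.5% of the catalyst stands as idle complex, an off-cycle form, and that is 3.22% of the charge. The neighbouring flask is the same charge read at 50 min. It holds target 33.7%, isomer of the product B 8.71% and isomer of the product A 3.28%. The same subtraction leaves 51.7%, and that flask gives 51.2% of free substrate.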